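Everything rests on cutting through ring D, the resorcinol. Its two hydroxyls are meta and its two fusion carbons (D1 on benzofuran C3, D6 on the ring-C carbon C-d) are adjacent, the imprint of a cyclohexane-1,3-dione that can be built from acyclic carbons. The precursor is a finished 2-arylbenzofuran carrying a 3-oxobut-1-ynyl group on C3 and a methyl 3-oxobutanoate chain on C4. In one operation methoxide adds the keto ester carbon to the ynone, closing seven-membered ring C, then acylates the acetyl methyl with the ester, closing and aromatising ring D: two C–C bonds, two rings. Aryl coupling at C-d and an asymmetric hydroboration that moves oxygen to the neighbouring C-a finish the target.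

Key step: step 9

Labels: benzofuran numbering is O1, C2, C3, C3a, C4–C7, C7a. Ring A is the benzofuran benzene ring, ring B the furan, and ring D the resorcinol ring, numbered D1 (bonded to C3) to D6 (bonded to C-d), with oxygen on D3 and D5. Ring C is the seven-membered ring C3–C3a–C4–C-a–C-d–D6–D1, where C-a is bonded to C4 and C-d to D6. The single stereocentre of the target is C-d, and it is (S).

Assumption: the facial sense of IpcBH2 made from (+)-α-pinene is carried over from 1-arylcycloalkenes, which predicts (S) at C-d. If the sense proves opposite, the reagent from (−)-α-pinene is used in the same way.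

Step 1
Reactants: 1 3,5-dihydroxyphenylacetic acid
Product: 2 benzyl 2-[3,5-bis(benzyloxy)phenyl]acetate
Conditions: BnBr (3.5 equiv), K2CO3, DMF, 60 °C
Reagents that add atoms: benzyl bromide, BrCc1ccccc1
Why: Williamson etherification of both phenols and SN2 alkylation of the carboxylate proceed together under carbonate, so protection of the phenols and masking of the acid cost a single operation.

Step 2
Reactants: 2 benzyl 2-[3,5-bis(benzyloxy)phenyl]acetate
Product: 3 benzyl 2-[3,5-bis(benzyloxy)-2-iodophenyl]acetate
Conditions: NIS (1.05 equiv), MeCN, 0 °C → rt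
Reagents that add atoms: N-iodosuccinimide, O=C1CCC(=O)N1I
Why: Electrophilic aromatic iodination should go to C2, which is para to one benzyloxy group and ortho to the other, because C4 lies crowded between two benzyloxy groups and the phenyl rings of the benzyl groups are not activated.

Step 3
Reactants: 3 benzyl 2-[3,5-bis(benzyloxy)-2-iodophenyl]acetate; 4 1-(benzyloxy)-4-ethynylbenzene
Product: 5 benzyl 2-[3,5-bis(benzyloxy)-2-{[4-(benzyloxy)phenyl]ethynyl}phenyl]acetate
Conditions: PdCl2(PPh3)2 (5 mol %), CuI (10 mol %), Et3N–DMF, 60 °C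
Reagents that add atoms: none
Why: Sonogashira coupling: the aryl iodide adds oxidatively to zerovalent palladium in spite of its two ortho substituents, the slim copper acetylide transfers the alkyne, and ester and ethers are inert to Et3N.

Step 4
Reactants: 5 benzyl 2-[3,5-bis(benzyloxy)-2-{[4-(benzyloxy)phenyl]ethynyl}phenyl]acetate
Product: 6 benzyl 2-{6-(benzyloxy)-2-[4-(benzyloxy)phenyl]-3-iodo-1-benzofuran-4-yl}acetate
Conditions: I2 (2 equiv), CH2Cl2, rt; Na2S2O3 aq wash
Reagents that add atoms: iodine, II
Why: Electrophilic 5-endo-dig iodocyclisation of an ortho-alkynyl aryl ether (Larock benzofuran synthesis): the ether oxygen next to the alkyne attacks the iodonium-activated triple bond at the carbon bearing the 4-benzyloxyphenyl group, iodide strips the benzyl group from the oxonium ion, and the remote benzyl ethers and the ester, whose carbonyl could only close a less favourable larger ring, stay out.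

Step 5
Reactants: 6 benzyl 2-{6-(benzyloxy)-2-[4-(benzyloxy)phenyl]-3-iodo-1-benzofuran-4-yl}acetate
Product: 7 2-{6-(benzyloxy)-2-[4-(benzyloxy)phenyl]-3-iodo-1-benzofuran-4-yl}acetic acid
Conditions: LiOH·H2O, THF–MeOH–H2O, rt; then 1 M HCl
Reagents that add atoms: lithium hydroxide, [Li+].[OH-]
Why: Saponification of the benzyl ester by acyl–oxygen cleavage is mild enough for the aryl iodide and the benzyl ethers and is done at this stage because no base-sensitive ynone is yet present.

Step 6
Reactants: 7 2-{6-(benzyloxy)-2-[4-(benzyloxy)phenyl]-3-iodo-1-benzofuran-4-yl}acetic acid; 8 potassium methyl malonate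
Product: 10 methyl 4-{6-(benzyloxy)-2-[4-(benzyloxy)phenyl]-3-iodo-1-benzofuran-4-yl}-3-oxobutanoate, via acyl imidazolide 9 (not isolated)
Conditions: CDI, THF, rt; then 8, MgCl2, Et3N, MeCN–THF, rt → 45 °C; 1 M HCl
Reagents that add atoms: 1,1'-carbonyldiimidazole, O=C(n1ccnc1)n1ccnc1 (imidazolyl group, kept only in 9)
Why: Masamune–Brooks homologation: the acyl imidazolide acylates the magnesium enolate of the malonate half ester and loss of CO2 gives the β-keto ester under almost neutral conditions, which avoids the enolisation problems of a crossed Claisen condensation on an arylacetate.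

Step 7
Reactants: 10 methyl 4-{6-(benzyloxy)-2-[4-(benzyloxy)phenyl]-3-iodo-1-benzofuran-4-yl}-3-oxobutanoate; 11 but-3-yn-2-ol (racemic)
Product: 12 methyl 4-{6-(benzyloxy)-2-[4-(benzyloxy)phenyl]-3-(3-hydroxybut-1-yn-1-yl)-1-benzofuran-4-yl}-3-oxobutanoate (racemic at the carbinol carbon)
Conditions: PdCl2(PPh3)2 (5 mol %), CuI (5 mol %), Et3N, THF, 50 °C
Reagents that add atoms: none
Why: Sonogashira coupling of the reactive 3-iodobenzofuran; the side chain is brought in at the alcohol oxidation level so that no amine can add to an ynone, and Et3N is too weak to turn the β-keto ester into a competing carbon nucleophile.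

Step 8
Reactants: 12 methyl 4-{6-(benzyloxy)-2-[4-(benzyloxy)phenyl]-3-(3-hydroxybut-1-yn-1-yl)-1-benzofuran-4-yl}-3-oxobutanoate
Product: 13 methyl 4-{6-(benzyloxy)-2-[4-(benzyloxy)phenyl]-3-(3-oxobut-1-yn-1-yl)-1-benzofuran-4-yl}-3-oxobutanoate
Conditions: activated MnO2 (excess), CH2Cl2, rt
Reagents that add atoms: none
Why: MnO2 oxidation is selective for the activated propargylic alcohol, is neutral and heterogeneous, leaves the β-keto ester and benzyl ethers alone, erases the carbinol stereocentre and releases the sensitive ynone only directly before it is used.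

Step 9
Reactants: 13 methyl 4-{6-(benzyloxy)-2-[4-(benzyloxy)phenyl]-3-(3-oxobut-1-yn-1-yl)-1-benzofuran-4-yl}-3-oxobutanoate
Product: 16 tetracyclic resorcinol ketone (C-d carbonyl; C-a methylene; free OH on D3 and D5; benzyloxy on C6 and on the C2-phenyl group), via ring-C Michael adduct 14 (not isolated), via cyclohexenedione tautomer 15 (not isolated)
Conditions: NaOMe (5 equiv), MeOH–THF 1:1 (0.01 M, degassed, Ar), 0 → 65 °C; then 1 M HCl
Reagents that add atoms: none
Why: Proposed new method: methoxide deprotonates the keto ester carbon of 13, which adds to the ynone carbon bonded to benzofuran C3 (7-exo-dig, ring C) to give 14 after protonation of the allenolate; the vinylogous enolate of 14 lets the exocyclic C=C isomerise, and the enolate of the acetyl methyl group is then acylated by the ester carbonyl (6-exo-trig, ring D) with loss of methoxide to give 15, which tautomerises irreversibly to the resorcinol 16. The closest known reaction type is the intermolecular base-mediated Michael–Claisen benzannulation of alkynyl ketones with malonates or β-keto esters to resorcinols; what is new is the tether, which makes the Michael step close a seven-membered carbocycle. No stereocentre is formed. Three selectivities are needed: carbon over oxygen attack on the ynone, carbon over oxygen acylation (2-pyranone formation), and Claisen over aldol closure. The first two are secured by methoxide matched to the methyl ester, since the enol ether and pyranone by-paths are reopened by methoxide addition and drain into the aromatic phenoxide as the only irreversible sink. The third is secured by ring C itself, because attack of the methyl enolate on the ring-C ketone would build a bridged bicycle with a bridgehead alkene that cannot dehydrate or aromatise and therefore falls apart again.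

Step 10
Reactants: 16 tetracyclic resorcinol ketone
Product: 17 tetrabenzyl ketone (as 16 with benzyloxy on D3 and D5)
Conditions: BnBr (2.4 equiv), K2CO3, DMF, rt → 50 °C
Reagents that add atoms: benzyl bromide, BrCc1ccccc1
Why: Williamson etherification: carbonate ionises both phenols (the one chelated to the ketone more slowly, hence DMF and gentle warming) but hardly the ring-C methylene, so O-benzylation should outrun C-alkylation and every phenol ends up under the same protecting group.

Step 11
Reactants: 17 tetrabenzyl ketone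
Product: 19 enol triflate (OTf on C-d; C-d=C-a double bond), via potassium enolate 18 (not isolated)
Conditions: KN(SiMe3)2, THF, −78 °C; PhNTf2, −78 → 0 °C
Reagents that add atoms: N-phenylbis(trifluoromethanesulfonimide), O=S(=O)(N(c1ccccc1)S(=O)(=O)C(F)(F)F)C(F)(F)F; KN(SiMe3)2, C[Si](C)(C)[N-][Si](C)(C)C.[K+] (potassium, kept only in 18)
Why: Enolate O-sulfonylation: the ketone can enolise only towards C-a, so KN(SiMe3)2 gives a single enolate that PhNTf2 traps on oxygen as the alkenyl triflate.

Step 12
Reactants: 19 enol triflate; 20 4-(benzyloxy)phenylboronic acid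
Product: 21 ring-C alkene (4-benzyloxyphenyl on C-d; H on C-a)
Conditions: Pd(PPh3)4 (5 mol %), K2CO3 aq, 1,4-dioxane, 80 °C
Reagents that add atoms: none
Why: Suzuki–Miyaura coupling of an alkenyl triflate with an arylboronic acid places the 4-benzyloxyphenyl group on C-d and leaves the C-d=C-a double bond in ring C for the oxygen transposition.

Step 13
Reactants: 21 ring-C alkene
Product: 23 trans alcohol (OH on C-a with R configuration; H on C-d with S configuration; OH and 4-benzyloxyphenyl trans), via isopinocampheylborane adduct 22 (not isolated)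
Conditions: (IpcBH2)2·TMEDA [from (+)-α-pinene], BF3·OEt2, THF, rt, filter; 21, −25 → 0 °C; then NaOH aq, H2O2, 0 °C → rt
Reagents that add atoms: hydrogen peroxide, OO; monoisopinocampheylborane, C[C@H]1[C@H](B)C[C@@H]2C[C@H]1C2(C)C (boron and isopinocampheyl group, kept only in 22)
Why: Brown asymmetric hydroboration–oxidation: boron goes to the less substituted C-a while the developing positive charge at C-d is stabilised by two electron-rich aryl groups, H and B add syn to the alkene face selected by the isopinocampheyl group (sense taken from 1-arylcycloalkenes), which sets C-d as (S) and C-a as (R), and peroxide replaces boron by oxygen with retention.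

Step 14
Reactants: 23 trans alcohol
Product: 24 (S)-pentabenzyl hopeafuran (C-a carbonyl; C-d methine S)
Conditions: Dess–Martin periodinane, NaHCO3 (solid), CH2Cl2, 0 °C
Reagents that add atoms: none
Why: Dess–Martin oxidation works at 0 °C without amine base or strong acid, so the benzylic carbinol C-a becomes the ketone while the now enolisable, doubly benzylic C-d–H is not exposed to conditions that would racemise it.

Step 15
Reactants: 24 (S)-pentabenzyl hopeafuran
Product: 25 hopeafuran, (S) at C-d
Conditions: H2 (1 atm), Pd/C, EtOAc–MeOH, rt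
Reagents that add atoms: none
Why: Catalytic hydrogenolysis of the five benzyl aryl ethers on Pd/C under one atmosphere of hydrogen in neutral solvent should be faster than reduction of the hindered aryl ketone or of the tetrasubstituted furan C2–C3 bond, and the neutral medium leaves (S)-C-d intact.

Compound list
1 | 3,5-dihydroxyphenylacetic acid | O=C(O)Cc1cc(O)cc(O)c1 | starting material
2 | benzyl 2-[3,5-bis(benzyloxy)phenyl]acetate | O=C(OCc1ccccc1)Cc1cc(OCc2ccccc2)cc(OCc2ccccc2)c1 | intermediate
3 | benzyl 2-[3,5-bis(benzyloxy)-2-iodophenyl]acetate | O=C(OCc1ccccc1)Cc1cc(OCc2ccccc2)cc(OCc2ccccc2)c1I | intermediate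
4 | 1-(benzyloxy)-4-ethynylbenzene | C#Cc1ccc(OCc2ccccc2)cc1 | starting material
5 | benzyl 2-[3,5-bis(benzyloxy)-2-{[4-(benzyloxy)phenyl]ethynyl}phenyl]acetate | O=C(OCc1ccccc1)Cc1cc(OCc2ccccc2)cc(OCc2ccccc2)c1C#Cc1ccc(OCc2ccccc2)cc1 | intermediate
6 | benzyl 2-{6-(benzyloxy)-2-[4-(benzyloxy)phenyl]-3-iodo-1-benzofuran-4-yl}acetate | O=C(OCc1ccccc1)Cc1cc(OCc2ccccc2)cc2oc(-c3ccc(OCc4ccccc4)cc3)c(I)c12 | intermediate
7 | 2-{6-(benzyloxy)-2-[4-(benzyloxy)phenyl]-3-iodo-1-benzofuran-4-yl}acetic acid | O=C(O)Cc1cc(OCc2ccccc2)cc2oc(-c3ccc(OCc4ccccc4)cc3)c(I)c12 | intermediate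
8 | potassium methyl malonate | COC(=O)CC(=O)[O-].[K+] | starting material
9 | acyl imidazolide of 7 (not isolated) | O=C(Cc1cc(OCc2ccccc2)cc2oc(-c3ccc(OCc4ccccc4)cc3)c(I)c12)n1ccnc1 | intermediate
10 | methyl 4-{6-(benzyloxy)-2-[4-(benzyloxy)phenyl]-3-iodo-1-benzofuran-4-yl}-3-oxobutanoate | COC(=O)CC(=O)Cc1cc(OCc2ccccc2)cc2oc(-c3ccc(OCc4ccccc4)cc3)c(I)c12 | intermediate
11 | but-3-yn-2-ol (racemic) | CC(O)C#C | starting material
12 | methyl 4-{6-(benzyloxy)-2-[4-(benzyloxy)phenyl]-3-(3-hydroxybut-1-yn-1-yl)-1-benzofuran-4-yl}-3-oxobutanoate (racemic carbinol) | COC(=O)CC(=O)Cc1cc(OCc2ccccc2)cc2oc(-c3ccc(OCc4ccccc4)cc3)c(C#CC(C)O)c12 | intermediate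
13 | methyl 4-{6-(benzyloxy)-2-[4-(benzyloxy)phenyl]-3-(3-oxobut-1-yn-1-yl)-1-benzofuran-4-yl}-3-oxobutanoate | COC(=O)CC(=O)Cc1cc(OCc2ccccc2)cc2oc(-c3ccc(OCc4ccccc4)cc3)c(C#CC(C)=O)c12 | intermediate
14 | ring-C Michael adduct, C3 and C4 bridged by C(=CH–COCH3)–CH(CO2Me)–C(=O)–CH2 (alkene geometry and CH centre labile; not isolated) | COC(=O)C1C(=O)Cc2cc(OCc3ccccc3)cc3oc(-c4ccc(OCc5ccccc5)cc4)c(c23)C1=CC(C)=O | intermediate
15 | cyclohexenedione tautomer of 16 (labile CH centre; not isolated) | O=C1Cc2cc(OCc3ccccc3)cc3oc(-c4ccc(OCc5ccccc5)cc4)c(c23)C2=CC(=O)CC(=O)C12 | intermediate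
16 | tetracyclic resorcinol ketone (C-d carbonyl, C-a methylene, OH on D3 and D5) | O=C1Cc2cc(OCc3ccccc3)cc3oc(-c4ccc(OCc5ccccc5)cc4)c(c23)-c2cc(O)cc(O)c21 | intermediate
17 | tetrabenzyl ketone (benzyloxy on D3 and D5) | O=C1Cc2cc(OCc3ccccc3)cc3oc(-c4ccc(OCc5ccccc5)cc4)c(c23)-c2cc(OCc3ccccc3)cc(OCc3ccccc3)c21 | intermediate
18 | potassium enolate of 17 (not isolated) | [K+].[O-]C1=Cc2cc(OCc3ccccc3)cc3oc(-c4ccc(OCc5ccccc5)cc4)c(c23)-c2cc(OCc3ccccc3)cc(OCc3ccccc3)c21 | intermediate
19 | enol triflate (OTf on C-d, C-d=C-a) | FC(F)(F)S(=O)(=O)OC1=Cc2cc(OCc3ccccc3)cc3oc(-c4ccc(OCc5ccccc5)cc4)c(c23)-c2cc(OCc3ccccc3)cc(OCc3ccccc3)c21 | intermediate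
20 | 4-(benzyloxy)phenylboronic acid | OB(O)c1ccc(OCc2ccccc2)cc1 | starting material
21 | ring-C alkene (4-benzyloxyphenyl on C-d) | C1(-c2ccc(OCc3ccccc3)cc2)=Cc2cc(OCc3ccccc3)cc3oc(-c4ccc(OCc5ccccc5)cc4)c(c23)-c2cc(OCc3ccccc3)cc(OCc3ccccc3)c21 | intermediate
22 | isopinocampheylborane adduct, BH(Ipc) on C-a (R), H on C-d (S) (not isolated) | C[C@H]1[C@H](B[C@H]2c3cc(OCc4ccccc4)cc4oc(-c5ccc(OCc6ccccc6)cc5)c(c34)-c3cc(OCc4ccccc4)cc(OCc4ccccc4)c3[C@@H]2c2ccc(OCc3ccccc3)cc2)C[C@@H]2C[C@H]1C2(C)C | intermediate
23 | trans alcohol, C-a (R), C-d (S) | O[C@H]1c2cc(OCc3ccccc3)cc3oc(-c4ccc(OCc5ccccc5)cc4)c(c23)-c2cc(OCc3ccccc3)cc(OCc3ccccc3)c2[C@@H]1c1ccc(OCc2ccccc2)cc1 | intermediate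
24 | (S)-pentabenzyl hopeafuran | O=C1c2cc(OCc3ccccc3)cc3oc(-c4ccc(OCc5ccccc5)cc4)c(c23)-c2cc(OCc3ccccc3)cc(OCc3ccccc3)c2[C@@H]1c1ccc(OCc2ccccc2)cc1 | intermediate
25 | hopeafuran, (S) | O=C1c2cc(O)cc3oc(-c4ccc(O)cc4)c(c23)-c2cc(O)cc(O)c2[C@@H]1c1ccc(O)cc1 | target

Total step count: 15. Longest linear sequence: 15 steps (1 → 25).

Steps most likely to fail

1. Step 9.
- Risk: the tethered conjugate addition may be outrun by oligomerisation of the ynone or by oxygen-centred addition, or the Claisen closure may stall once ring C has formed.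
- Fallback: this uses known chemistry and brings ring D in preformed. It sets out from acid 7. Suzuki–Miyaura coupling with commercial 3,5-bis(benzyloxy)phenylboronic acid (OB(O)c1cc(OCc2ccccc2)cc(OCc2ccccc2)c1; Pd(PPh3)4, K2CO3, dioxane–H2O, 90 °C) should give 2-{3-[3,5-bis(benzyloxy)phenyl]-6-(benzyloxy)-2-[4-(benzyloxy)phenyl]-1-benzofuran-4-yl}acetic acid F1. Its mixed anhydride with trifluoroacetic anhydride (CH2Cl2, 0 °C → rt) should then undergo intramolecular Friedel–Crafts acylation. The attack occurs at either of the two equivalent positions ortho to the biaryl bond, each activated by an ortho and a para benzyloxy group. This closes ring C and comes back to the route at ketone 17, so steps 6 to 10 are bypassed.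

2. Step 13.
- Risk: hydroboration of the crowded triaryl alkene may be slow, which would allow loss of α-pinene from the reagent and an achiral borane background. Facial selectivity on the tub-shaped ring C may also be poor.
- Fallback: this replaces reagent control with resolution and sets out from alkene 21. BH3·SMe2 (THF, 0 °C → rt) followed by NaOH/H2O2 should give the racemic trans alcohol, that is 23 together with the enantiomer of 23 F2. Acylation follows with (1S)-(−)-camphanic chloride (CC1(C)[C@@]2(C)CC[C@]1(C(=O)Cl)OC2=O; pyridine, DMAP, CH2Cl2). It should give the camphanate of 23 F3 and the camphanate of the enantiomer F4, which are separated by crystallisation or chromatography. Methanolysis of F3 (K2CO3, MeOH–THF, rt) is harmless at the alcohol stage, where C-d is not enolisable, and returns to the route at alcohol 23.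

3. Step 15.
- Risk: over-reduction of the aryl ketone or of the furan double bond, incomplete cleavage of the five ethers, or erosion of configuration at C-d on long contact with the catalyst.
- Fallback: this is a non-reductive ether cleavage that sets out from 24. BCl3 with pentamethylbenzene as benzyl cation scavenger (CH2Cl2, −78 °C, MeOH quench) removes all benzyl groups by Lewis acid assisted C–O heterolysis and leads directly to 25. No hydrogen or metal surface is involved, and this fallback makes no new compound (F0).

Further compounds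
F1 | step 9 | 2-{3-[3,5-bis(benzyloxy)phenyl]-6-(benzyloxy)-2-[4-(benzyloxy)phenyl]-1-benzofuran-4-yl}acetic acid | O=C(O)Cc1cc(OCc2ccccc2)cc2oc(-c3ccc(OCc4ccccc4)cc3)c(-c3cc(OCc4ccccc4)cc(OCc4ccccc4)c3)c12
F2 | step 13 | enantiomer of 23, C-a (S), C-d (R) | O[C@@H]1c2cc(OCc3ccccc3)cc3oc(-c4ccc(OCc5ccccc5)cc4)c(c23)-c2cc(OCc3ccccc3)cc(OCc3ccccc3)c2[C@H]1c1ccc(OCc2ccccc2)cc1
F3 | step 13 | (1S,4R)-camphanate of 23 | CC1(C)[C@@]2(C)CC[C@]1(C(=O)O[C@H]3c4cc(OCc5ccccc5)cc5oc(-c6ccc(OCc7ccccc7)cc6)c(c45)-c4cc(OCc5ccccc5)cc(OCc5ccccc5)c4[C@@H]3c3ccc(OCc4ccccc4)cc3)OC2=O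
F4 | step 13 | (1S,4R)-camphanate of F2 | CC1(C)[C@@]2(C)CC[C@]1(C(=O)O[C@@H]3c4cc(OCc5ccccc5)cc5oc(-c6ccc(OCc7ccccc7)cc6)c(c45)-c4cc(OCc5ccccc5)cc(OCc5ccccc5)c4[C@H]3c3ccc(OCc4ccccc4)cc3)OC2=O
F0 | step 15 | none | none
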